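The flavone is disconnected at C4–C4a. In the target the piperidinyl-bearing carbon C6 of ring A lies para to C8a, so the phenol that becomes ring A has two equivalent carbons ortho to its oxygen (the future C4a and C8). An intramolecular Friedel–Crafts acylation of a (Z)-3-aryloxycinnamic acid therefore closes the pyranone ring (ring C) and fixes the 5,7-dioxygenated, 6-substituted pattern in one operation, with no 8-isomer possible. The precursor carries two methyl ethers and the finished (R)-N-methylpiperidine, whose stereocentre is set earlier by Grignard addition to an (S)-tert-butanesulfinyl imine; the phenol is joined to ethyl phenylpropiolate by oxa-Michael addition.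

Key step: step 9

Assumption: 4-chlorobutylmagnesium bromide is made just before use from commercial 1-bromo-4-chlorobutane and magnesium, and any E ester formed beside the Z ester in step 7 is expected to converge on the same product in the acid of step 9.

Step 1
Reactants: 1 4-hydroxy-2,6-dimethoxybenzaldehyde
Product: 2 4-(benzyloxy)-2,6-dimethoxybenzaldehyde
Conditions: BnBr, K2CO3, DMF, rt
Reagents that add atoms: benzyl bromide, BrCc1ccccc1
Why: Williamson ether synthesis, in which the acidic phenol para to the formyl group is deprotonated by K2CO3 and displaces bromide by SN2, masking the future O1 oxygen as an ether that hydrogenolysis removes without touching the methyl ethers.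

Step 2
Reactants: 2 4-(benzyloxy)-2,6-dimethoxybenzaldehyde; 3 (S)-2-methylpropane-2-sulfinamide
Product: 4 (S,E)-N-[4-(benzyloxy)-2,6-dimethoxybenzylidene]-2-methylpropane-2-sulfinamide
Conditions: Ti(OEt)4 (2 equiv), THF, 65 °C
Reagents that add atoms: none
Why: Condensation of an aldehyde with tert-butanesulfinamide to the N-sulfinyl aldimine, where Ti(OEt)4 serves as Lewis acid and water scavenger and should drive even this electron-rich, di-ortho-substituted aldehyde to the E-imine without disturbing the sulfur stereocentre.

Step 3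
Reactants: 4 (S,E)-N-[4-(benzyloxy)-2,6-dimethoxybenzylidene]-2-methylpropane-2-sulfinamide
Product: 5 (S)-N-{(R)-1-[4-(benzyloxy)-2,6-dimethoxyphenyl]-5-chloropentyl}-2-methylpropane-2-sulfinamide
Conditions: Cl(CH2)4MgBr (2 equiv; from Br(CH2)4Cl, Mg, Et2O), CH2Cl2, −48 °C → 0 °C; sat. aq NH4Cl
Reagents that add atoms: 4-chlorobutylmagnesium bromide, ClCCCC[Mg]Br
Why: 1,2-Addition of a Grignard reagent to an N-tert-butanesulfinyl aldimine in a non-coordinating solvent, where magnesium bridges the sulfinyl oxygen in a six-membered chair with tert-butyl equatorial and so delivers the alkyl group to the Re face of the (S)-sulfinyl E-imine, setting the benzylic stereocentre as R while the primary chloride stays inert in the cold.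

Step 4
Reactants: 5 (S)-N-{(R)-1-[4-(benzyloxy)-2,6-dimethoxyphenyl]-5-chloropentyl}-2-methylpropane-2-sulfinamide
Product: 7 (R)-2-[4-(benzyloxy)-2,6-dimethoxyphenyl]piperidine, via chloroamine hydrochloride 6 (not isolated)
Conditions: HCl (4 M in dioxane, 3 equiv), MeOH, 0 °C, 30 min; evaporate; K2CO3, NaI (cat.), MeCN, 60 °C
Reagents that add atoms: none
Why: Acidolysis of the sulfinamide S–N bond (kept cold and brief so that the electron-rich benzylic C–N bond is not ionised) followed by intramolecular SN2 N-alkylation of the freed primary amine (6-exo-tet, iodide-assisted), neither event breaking a bond at the stereocentre.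

Step 5
Reactants: 7 (R)-2-[4-(benzyloxy)-2,6-dimethoxyphenyl]piperidine
Product: 8 (R)-2-[4-(benzyloxy)-2,6-dimethoxyphenyl]-1-methylpiperidine
Conditions: aq HCHO (37%), NaBH(OAc)3, ClCH2CH2Cl, rt
Reagents that add atoms: formaldehyde, C=O
Why: Reductive amination, in which the secondary amine and formaldehyde form an iminium ion that NaBH(OAc)3 reduces, giving mono-N-methylation without quaternisation and without touching the adjacent stereocentre.

Step 6
Reactants: 8 (R)-2-[4-(benzyloxy)-2,6-dimethoxyphenyl]-1-methylpiperidine
Product: 9 (R)-3,5-dimethoxy-4-(1-methylpiperidin-2-yl)phenol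
Conditions: H2 (1 atm), Pd/C (10 wt%), EtOH, rt
Reagents that add atoms: none
Why: Catalytic hydrogenolysis of a benzyl aryl ether, which under neutral conditions at room temperature should be much faster than cleavage of the hindered benzylic C–N bond of the tertiary amine, so only the phenol is unveiled.

Step 7
Reactants: 9 (R)-3,5-dimethoxy-4-(1-methylpiperidin-2-yl)phenol; 10 ethyl 3-phenylprop-2-ynoate
Product: 11 ethyl (Z)-3-{3,5-dimethoxy-4-[(R)-1-methylpiperidin-2-yl]phenoxy}-3-phenylprop-2-enoate
Conditions: Cs2CO3 (0.3 equiv), DMF, 40–50 °C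
Reagents that add atoms: none
Why: Base-mediated oxa-Michael addition of a phenoxide to an alkynoate, where attack at the phenyl-bearing β-carbon and anti protonation should place the aryloxy group cis to the ester (Z), the mild non-acidic conditions keeping the para-hydroxybenzylic amine from opening through a quinone methide.

Step 8
Reactants: 11 ethyl (Z)-3-{3,5-dimethoxy-4-[(R)-1-methylpiperidin-2-yl]phenoxy}-3-phenylprop-2-enoate
Product: 12 (Z)-3-{3,5-dimethoxy-4-[(R)-1-methylpiperidin-2-yl]phenoxy}-3-phenylprop-2-enoic acid
Conditions: LiOH·H2O (3 equiv), THF/MeOH/H2O, rt → 40 °C; then 1 M HCl to pH ≈ 6.5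
Reagents that add atoms: lithium hydroxide, [Li+].[OH-]
Why: Saponification of the ethyl ester, in which hydroxide should attack the ester carbonyl faster than it displaces the electron-rich aryloxide from the β-carbon of this vinylogous carbonate, so the enol ether and its geometry are retained and neutralisation to the isoelectric point gives the amino acid.

Step 9
Reactants: 12 (Z)-3-{3,5-dimethoxy-4-[(R)-1-methylpiperidin-2-yl]phenoxy}-3-phenylprop-2-enoic acid
Product: 13 (R)-5,7-dimethoxy-6-(1-methylpiperidin-2-yl)-2-phenyl-4H-chromen-4-one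
Conditions: P2O5/MeSO3H (1:10 w/w), 0 °C → rt; ice, then aq NaOH to pH 9
Reagents that add atoms: none
Why: In P2O5/MeSO3H the carboxylic acid becomes a mixed anhydride that ionises to an acylium ion; because this carbon sits cis to the aryloxy group on the Z-alkene, the ring carbon ortho to the ether oxygen attacks it and loss of a proton restores the aromatic ring, which is an intramolecular Friedel–Crafts acylation and matches the classical closure of 3-aryloxycinnamic acids to flavones as the closest known reaction type. The pyranone ring closes in a six-membered mode with the acylium C≡O left outside the new ring (6-exo-dig with respect to the acylium carbon). No stereocentre is created; the existing piperidine C2 is carried through as the N-protonated ammonium, a poor leaving group, so the benzylic C–N bond should not ionise at or below room temperature. The only selectivity needed is the choice of ortho carbon, and the substrate secures it: the two ortho carbons are equivalent, each flanked by the ether oxygen and a methoxy group and para to the other methoxy group, so either attack gives the 5,7-dimethoxy-6-substituted chromenone and no 8-isomer can form. Any E acid present is expected to equilibrate with the Z acid through the O-protonated, oxocarbenium-like form and so to give the same product.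

Step 10
Reactants: 13 (R)-5,7-dimethoxy-6-(1-methylpiperidin-2-yl)-2-phenyl-4H-chromen-4-one
Product: 14 (R)-5,7-dihydroxy-6-(1-methylpiperidin-2-yl)-2-phenyl-4H-chromen-4-one
Conditions: BBr3 (6 equiv), CH2Cl2, −78 °C → rt; then ice/aq NaHCO3 (pH 7–8)
Reagents that add atoms: none
Why: Lewis-acid cleavage of aryl methyl ethers with BBr3 (O-coordination, then SN2 attack of bromide on methyl), assisted at the 5-methoxy group by chelation to the C4 carbonyl, with the amine tied up as its boron adduct and the cold aprotic medium avoiding both pyranone ring opening (Wessely–Moser rearrangement of the 6-substituent to C8) and ionisation of the benzylic C–N bond.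

Compound list
1 | 4-hydroxy-2,6-dimethoxybenzaldehyde | COc1cc(O)cc(OC)c1C=O | starting material
2 | 4-(benzyloxy)-2,6-dimethoxybenzaldehyde | COc1cc(OCc2ccccc2)cc(OC)c1C=O | intermediate
3 | (S)-2-methylpropane-2-sulfinamide | CC(C)(C)[S@](=O)N | starting material
4 | (S,E)-N-[4-(benzyloxy)-2,6-dimethoxybenzylidene]-2-methylpropane-2-sulfinamide | CC(C)(C)[S@](=O)/N=C/c1c(OC)cc(OCc2ccccc2)cc1OC | intermediate
5 | (S)-N-{(R)-1-[4-(benzyloxy)-2,6-dimethoxyphenyl]-5-chloropentyl}-2-methylpropane-2-sulfinamide | CC(C)(C)[S@](=O)N[C@H](CCCCCl)c1c(OC)cc(OCc2ccccc2)cc1OC | intermediate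
6 | (R)-1-[4-(benzyloxy)-2,6-dimethoxyphenyl]-5-chloropentan-1-amine hydrochloride | Cl.N[C@H](CCCCCl)c1c(OC)cc(OCc2ccccc2)cc1OC | intermediate (not isolated)
7 | (R)-2-[4-(benzyloxy)-2,6-dimethoxyphenyl]piperidine | N1CCCC[C@@H]1c1c(OC)cc(OCc2ccccc2)cc1OC | intermediate
8 | (R)-2-[4-(benzyloxy)-2,6-dimethoxyphenyl]-1-methylpiperidine | CN1CCCC[C@@H]1c1c(OC)cc(OCc2ccccc2)cc1OC | intermediate
9 | (R)-3,5-dimethoxy-4-(1-methylpiperidin-2-yl)phenol | CN1CCCC[C@@H]1c1c(OC)cc(O)cc1OC | intermediate
10 | ethyl 3-phenylprop-2-ynoate | CCOC(=O)C#Cc1ccccc1 | starting material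
11 | ethyl (Z)-3-{3,5-dimethoxy-4-[(R)-1-methylpiperidin-2-yl]phenoxy}-3-phenylprop-2-enoate | CN1CCCC[C@@H]1c1c(OC)cc(O/C(=C\C(=O)OCC)c2ccccc2)cc1OC | intermediate
12 | (Z)-3-{3,5-dimethoxy-4-[(R)-1-methylpiperidin-2-yl]phenoxy}-3-phenylprop-2-enoic acid | CN1CCCC[C@@H]1c1c(OC)cc(O/C(=C\C(O)=O)c2ccccc2)cc1OC | intermediate
13 | (R)-5,7-dimethoxy-6-(1-methylpiperidin-2-yl)-2-phenyl-4H-chromen-4-one | CN1CCCC[C@@H]1c1c(OC)cc2oc(-c3ccccc3)cc(=O)c2c1OC | intermediate
14 | (R)-5,7-dihydroxy-6-(1-methylpiperidin-2-yl)-2-phenyl-4H-chromen-4-one | CN1CCCC[C@@H]1c1c(O)cc2oc(-c3ccccc3)cc(=O)c2c1O | target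

Total step count: 10. Longest linear sequence: 10 steps, from 1 to 14; compounds 3 and 10 enter as commercial materials.

Steps most likely to fail

Step 9. The benzylic C–N bond may ionise in the strongly acidic medium, eroding the configuration or fragmenting the substrate, and the very electron-rich ring may be sulfonylated in competition with acylation. The fallback sets out from 9 and comes back at 13, closing ring C at O1–C2 under basic conditions while still relying on the two equivalent ortho carbons of the phenol.
- Magnesium-mediated ortho-formylation (MgCl2, Et3N, paraformaldehyde, MeCN, 70 °C) should give 6-hydroxy-2,4-dimethoxy-3-[(R)-1-methylpiperidin-2-yl]benzaldehyde F1.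
- Addition of lithium phenylacetylide (PhC≡CLi from phenylacetylene and n-BuLi, 2.5 equiv, THF, −78 °C → 0 °C) should give 1-{6-hydroxy-2,4-dimethoxy-3-[(R)-1-methylpiperidin-2-yl]phenyl}-3-phenylprop-2-yn-1-ol F2 as a mixture of carbinol epimers.
- Oxidation with MnO2 in CH2Cl2 should give 1-{6-hydroxy-2,4-dimethoxy-3-[(R)-1-methylpiperidin-2-yl]phenyl}-3-phenylprop-2-yn-1-one F3.
- K2CO3 in acetone should then close the ring by 6-endo-dig oxa-Michael addition of the phenoxide to give 13.

Step 3. Alkyl transfer may be slow or show poor facial selectivity, because an ortho-methoxy group can compete with the sulfinyl oxygen for magnesium and the hindered, electron-rich imine may suffer β-hydride reduction instead of addition. The fallback sets out from 4 and comes back at 9, building the piperidine by allylation and metathesis instead of alkylation.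
- Barbier-type allylation with indium metal and allyl bromide (THF, 60 °C), a more reactive nucleophile that is also delivered to the Re face through a six-membered chair, should give (S)-N-{(R)-1-[4-(benzyloxy)-2,6-dimethoxyphenyl]but-3-en-1-yl}-2-methylpropane-2-sulfinamide F4.
- N-Allylation (LiN(SiMe3)2, allyl bromide, THF/DMF) should give (S)-N-allyl-N-{(R)-1-[4-(benzyloxy)-2,6-dimethoxyphenyl]but-3-en-1-yl}-2-methylpropane-2-sulfinamide F5.
- Ring-closing metathesis (second-generation Grubbs catalyst, CH2Cl2, 40 °C) should give (R)-2-[4-(benzyloxy)-2,6-dimethoxyphenyl]-1-[(S)-tert-butylsulfinyl]-1,2,3,6-tetrahydropyridine F6.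
- Brief treatment with HCl in MeOH at 0 °C should give (R)-2-[4-(benzyloxy)-2,6-dimethoxyphenyl]-1,2,3,6-tetrahydropyridine F7.
- Reductive methylation (aq HCHO, NaBH(OAc)3) should give (R)-2-[4-(benzyloxy)-2,6-dimethoxyphenyl]-1-methyl-1,2,3,6-tetrahydropyridine F8.
- Hydrogenation over Pd/C should saturate the ring alkene and cleave the benzyl ether in the same operation to give 9.

Step 10. Cleavage of the 7-methyl ether may be incomplete, or prolonged exposure of the freed phenols to the Lewis acid and the acid it generates may cause loss of configuration or opening and reclosure of ring C. The fallback sets out from 13 and comes back at 14, removing the two methyl groups in two mechanistically different stages.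
- BCl3 (CH2Cl2, −78 °C → 0 °C) should cleave only the chelated 5-methoxy group to give (R)-5-hydroxy-7-methoxy-6-(1-methylpiperidin-2-yl)-2-phenyl-4H-chromen-4-one F9.
- The remaining 7-methyl ether would then be removed by SN2 demethylation with NaSEt in DMF at 100 °C, under basic conditions in which the unprotonated amine is a poor leaving group, to give 14.

Further compounds
F1 | step 9 | 6-hydroxy-2,4-dimethoxy-3-[(R)-1-methylpiperidin-2-yl]benzaldehyde | CN1CCCC[C@@H]1c1c(OC)cc(O)c(C=O)c1OC
F2 | step 9 | 1-{6-hydroxy-2,4-dimethoxy-3-[(R)-1-methylpiperidin-2-yl]phenyl}-3-phenylprop-2-yn-1-ol (both carbinol epimers) | CN1CCCC[C@@H]1c1c(OC)cc(O)c(C(O)C#Cc2ccccc2)c1OC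
F3 | step 9 | 1-{6-hydroxy-2,4-dimethoxy-3-[(R)-1-methylpiperidin-2-yl]phenyl}-3-phenylprop-2-yn-1-one | CN1CCCC[C@@H]1c1c(OC)cc(O)c(C(=O)C#Cc2ccccc2)c1OC
F4 | step 3 | (S)-N-{(R)-1-[4-(benzyloxy)-2,6-dimethoxyphenyl]but-3-en-1-yl}-2-methylpropane-2-sulfinamide | CC(C)(C)[S@](=O)N[C@H](CC=C)c1c(OC)cc(OCc2ccccc2)cc1OC
F5 | step 3 | (S)-N-allyl-N-{(R)-1-[4-(benzyloxy)-2,6-dimethoxyphenyl]but-3-en-1-yl}-2-methylpropane-2-sulfinamide | CC(C)(C)[S@](=O)N(CC=C)[C@H](CC=C)c1c(OC)cc(OCc2ccccc2)cc1OC
F6 | step 3 | (R)-2-[4-(benzyloxy)-2,6-dimethoxyphenyl]-1-[(S)-tert-butylsulfinyl]-1,2,3,6-tetrahydropyridine | CC(C)(C)[S@](=O)N1CC=CC[C@@H]1c1c(OC)cc(OCc2ccccc2)cc1OC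
F7 | step 3 | (R)-2-[4-(benzyloxy)-2,6-dimethoxyphenyl]-1,2,3,6-tetrahydropyridine | N1CC=CC[C@@H]1c1c(OC)cc(OCc2ccccc2)cc1OC
F8 | step 3 | (R)-2-[4-(benzyloxy)-2,6-dimethoxyphenyl]-1-methyl-1,2,3,6-tetrahydropyridine | CN1CC=CC[C@@H]1c1c(OC)cc(OCc2ccccc2)cc1OC
F9 | step 10 | (R)-5-hydroxy-7-methoxy-6-(1-methylpiperidin-2-yl)-2-phenyl-4H-chromen-4-one | CN1CCCC[C@@H]1c1c(OC)cc2oc(-c3ccccc3)cc(=O)c2c1O
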